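Ring A is numbered C1 (pentyl), C2 (H), C3 (OH), C4 (O-aroyl), C5 (OH), C6 (acetyl); ring B is the 4-hydroxy-2-methoxy-6-propylbenzoyl unit.
Retrosynthesis: the ring B phenol is masked as a benzyl ether; ring A is cut at C1–C2 and C5–C6 with the depside ester left intact; the ester is then cut at its O–C4 bond (C4 being an sp3 carbon at that stage); the ring B acid is traced to divarinol.
Enabling feature: the three adjacent oxygens on C3, C4 and C5, followed by acetyl on C6 and pentyl on C1, make C2–C5 a 2-acyloxyacetoacetate (used as its bis-silyl dienol ether) and C6–C1 the two alkyne carbons of non-3-yn-2-one.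
Forward order: ring B acid from divarinol (formylation, 4-O-benzylation, 2-O-methylation, oxidation); carboxylate displacement on methyl 2-chloroacetoacetate; two-stage silylation to the diene; [4+2] addition and aromatisation to form ring A, the only ring built; hydrogenolysis.
Stereochemistry: the target is achiral, so nothing has to be controlled; the stereocentres of intermediates 9 and 14 are racemic and are erased in later steps.

Key step: step 8

Remark: the target SMILES has no stereocentre and no resolvable axis, so "single enantiomer" is taken to mean the one achiral compound; divarinol, methyl 2-chloroacetoacetate and non-3-yn-2-one are taken as purchased.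

Step 1
Reactants: 1 divarinol (5-propylbenzene-1,3-diol)
Product: 3 2,4-dihydroxy-6-propylbenzaldehyde, via aryl iminium chloride 2 (not isolated)
Conditions: POCl3, DMF, MeCN, 0 °C to rt; then H2O, 50 °C
Reagents that add atoms: N,N-dimethylformamide CN(C)C=O; water O
Why: Vilsmeier–Haack formylation should attack the ring carbon para to one hydroxyl and ortho to the other, not the doubly flanked carbon between the hydroxyls, as is usual for 5-alkylresorcinols, and water then hydrolyses the iminium salt to the aldehyde.

Step 2
Reactants: 3 2,4-dihydroxy-6-propylbenzaldehyde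
Product: 4 4-(benzyloxy)-2-hydroxy-6-propylbenzaldehyde
Conditions: BnBr (1.05 equiv), NaHCO3, MeCN, 60 °C
Reagents that add atoms: benzyl bromide BrCc1ccccc1
Why: Williamson etherification with a weak base and one equivalent of halide should alkylate only the more acidic 4-hydroxyl (para to the formyl group), because the 2-hydroxyl is tied up in a hydrogen bond to the aldehyde.

Step 3
Reactants: 4 4-(benzyloxy)-2-hydroxy-6-propylbenzaldehyde
Product: 5 4-(benzyloxy)-2-methoxy-6-propylbenzaldehyde
Conditions: MeI, K2CO3, DMF, rt
Reagents that add atoms: iodomethane CI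
Why: Williamson O-methylation of the remaining chelated phenol with carbonate and excess iodomethane in DMF is standard, and the aldehyde has no enolisable position.

Step 4
Reactants: 5 4-(benzyloxy)-2-methoxy-6-propylbenzaldehyde
Product: 6 4-(benzyloxy)-2-methoxy-6-propylbenzoic acid
Conditions: NaClO2, NaH2PO4, 2-methyl-2-butene, t-BuOH/THF/H2O, 0 °C to rt
Reagents that add atoms: sodium chlorite [Na+].[O-]Cl=O
Why: Pinnick oxidation converts even doubly ortho-substituted aldehydes into acids, and the alkene scavenger removes hypochlorous acid before it can chlorinate the electron-rich ring or touch the benzyl ether.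

Step 5
Reactants: 6 4-(benzyloxy)-2-methoxy-6-propylbenzoic acid; 7 methyl 2-chloroacetoacetate (methyl 2-chloro-3-oxobutanoate)
Product: 9 methyl 2-{[4-(benzyloxy)-2-methoxy-6-propylbenzoyl]oxy}-3-oxobutanoate, via potassium carboxylate 8 (not isolated)
Conditions: KHCO3 (1.0 equiv), DMF, rt; then 7, rt to 40 °C
Reagents that add atoms: none
Why: SN2 O-alkylation of a carboxylate by an α-chloro-β-keto ester is a standard route to 2-acyloxyacetoacetates; attack through the carboxylate oxygen is insensitive to the two ortho substituents, and preforming the salt with one equivalent of bicarbonate leaves no base to enolise the product.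

Step 6
Reactants: 9 methyl 2-{[4-(benzyloxy)-2-methoxy-6-propylbenzoyl]oxy}-3-oxobutanoate
Product: 10 methyl 2-{[4-(benzyloxy)-2-methoxy-6-propylbenzoyl]oxy}-3-(trimethylsilyloxy)but-2-enoate
Conditions: TMSCl, Et3N, toluene, rt; filtered and concentrated under argon, used crude
Reagents that add atoms: chlorotrimethylsilane C[Si](C)(C)Cl
Why: Soft enolisation and O-silylation of a β-keto ester with Et3N and TMSCl is the usual first stage towards 1,3-bis(silyloxy)dienes, and capping the ketone enol oxygen also removes the nucleophile that could take over the neighbouring aroyl group.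

Step 7
Reactants: 10 methyl 2-{[4-(benzyloxy)-2-methoxy-6-propylbenzoyl]oxy}-3-(trimethylsilyloxy)but-2-enoate
Product: 12 1-methoxy-1,3-bis(trimethylsilyloxy)buta-1,3-dien-2-yl 4-(benzyloxy)-2-methoxy-6-propylbenzoate, via lithium dienolate 11 (not isolated)
Conditions: LDA (1.1 equiv), THF, −78 °C; then TMSCl, −78 °C to 0 °C; hexane trituration, filtration under argon, used at once
Reagents that add atoms: chlorotrimethylsilane C[Si](C)(C)Cl
Why: Kinetic γ-deprotonation of the β-silyloxy enoate by LDA and O-silylation of the extended enolate is the standard second stage of the diene synthesis; the γ-methyl group is more acidic than the benzylic positions, and the two ortho substituents shield the aroyl carbonyl from the amide and from acyl transfer.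

Step 8
Reactants: 12 1-methoxy-1,3-bis(trimethylsilyloxy)buta-1,3-dien-2-yl 4-(benzyloxy)-2-methoxy-6-propylbenzoate; 13 non-3-yn-2-one
Product: 15 3-acetyl-2,6-dihydroxy-4-pentylphenyl 4-(benzyloxy)-2-methoxy-6-propylbenzoate, via cyclohexadiene cycloadduct 14 (not isolated)
Conditions: 13 (2–3 equiv), toluene, 100 °C, sealed tube; then 1 M HCl, THF, 0 °C to rt
Reagents that add atoms: none
Why: The CH2 terminus of diene 12, the carbon with the largest HOMO coefficient because three oxygen donors push electron density towards it, bonds to the pentyl-bearing β-carbon of ynone 13 while the ketene acetal carbon bonds to the α-carbon, in a concerted but strongly asynchronous Diels–Alder reaction (conjugate addition followed by closure of the allenolate onto the silyloxycarbenium ion would give the same adduct 14). The closest known reaction type is the [4+2] benzannulation of 1-alkoxy-1,3-bis(silyloxy)buta-1,3-dienes with acetylenic ketones and esters, to which the 2-aroyloxy group is added here as a spectator. Ring A closes as a six-membered carbocycle in the [4+2] mode, with C1–C2 and C5–C6 as the new bonds, and 14 aromatises in the acidic work-up: protodesilylation of the methyl silyl ketal gives a hemiketal that expels methanol, the silyl enol ether is hydrolysed, and the dienone enolises to the phenol held by a hydrogen bond to the acetyl group. No stereocentre remains, since the racemic ketal carbon of 14 becomes the aromatic C5. The step needs regioselectivity, which the matched push–pull polarisation of the two partners provides; loss of methanol instead of silanol, which hydrolytic Si–O cleavage before any ionisation of the ketal should secure; and an ester that stays on O4, which the two ortho substituents of the aroyl group favour by blocking attack at its carbonyl carbon.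

Step 9
Reactants: 15 3-acetyl-2,6-dihydroxy-4-pentylphenyl 4-(benzyloxy)-2-methoxy-6-propylbenzoate
Product: 16 3-acetyl-2,6-dihydroxy-4-pentylphenyl 4-hydroxy-2-methoxy-6-propylbenzoate (CNP0112527.0)
Conditions: H2 (1 atm), 10% Pd/C, EtOAc, rt, stopped after one equivalent of H2
Reagents that add atoms: none
Why: Hydrogenolysis of an aryl benzyl ether over palladium under neutral conditions should be faster than reduction of the hydrogen-bonded ortho-hydroxyaryl ketone, leaves the aryl ester alone, and the absence of base avoids acyl migration to the flanking phenols.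

Compound list
1 | divarinol (5-propylbenzene-1,3-diol) | CCCc1cc(O)cc(O)c1 | starting material
2 | [(2,4-dihydroxy-6-propylphenyl)methylidene]dimethyliminium chloride | CCCc1cc(O)cc(O)c1C=[N+](C)C.[Cl-] | intermediate
3 | 2,4-dihydroxy-6-propylbenzaldehyde | CCCc1cc(O)cc(O)c1C=O | intermediate
4 | 4-(benzyloxy)-2-hydroxy-6-propylbenzaldehyde | CCCc1cc(OCc2ccccc2)cc(O)c1C=O | intermediate
5 | 4-(benzyloxy)-2-methoxy-6-propylbenzaldehyde | CCCc1cc(OCc2ccccc2)cc(OC)c1C=O | intermediate
6 | 4-(benzyloxy)-2-methoxy-6-propylbenzoic acid | CCCc1cc(OCc2ccccc2)cc(OC)c1C(=O)O | intermediate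
7 | methyl 2-chloroacetoacetate (methyl 2-chloro-3-oxobutanoate, racemic) | CC(=O)C(Cl)C(=O)OC | starting material
8 | potassium 4-(benzyloxy)-2-methoxy-6-propylbenzoate | CCCc1cc(OCc2ccccc2)cc(OC)c1C(=O)[O-].[K+] | intermediate
9 | methyl 2-{[4-(benzyloxy)-2-methoxy-6-propylbenzoyl]oxy}-3-oxobutanoate (racemic, enolisable) | CCCc1cc(OCc2ccccc2)cc(OC)c1C(=O)OC(C(C)=O)C(=O)OC | intermediate
10 | methyl 2-{[4-(benzyloxy)-2-methoxy-6-propylbenzoyl]oxy}-3-(trimethylsilyloxy)but-2-enoate (E/Z mixture, geometry irrelevant) | CCCc1cc(OCc2ccccc2)cc(OC)c1C(=O)OC(C(=O)OC)=C(C)O[Si](C)(C)C | intermediate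
11 | lithium 2-{[4-(benzyloxy)-2-methoxy-6-propylbenzoyl]oxy}-1-methoxy-3-(trimethylsilyloxy)buta-1,3-dien-1-olate (geometry irrelevant) | CCCc1cc(OCc2ccccc2)cc(OC)c1C(=O)OC(C(=C)O[Si](C)(C)C)=C([O-])OC.[Li+] | intermediate
12 | 1-methoxy-1,3-bis(trimethylsilyloxy)buta-1,3-dien-2-yl 4-(benzyloxy)-2-methoxy-6-propylbenzoate (ketene acetal geometry irrelevant) | COC(O[Si](C)(C)C)=C(OC(=O)c1c(CCC)cc(OCc2ccccc2)cc1OC)C(=C)O[Si](C)(C)C | intermediate
13 | non-3-yn-2-one | CCCCCC#CC(C)=O | starting material
14 | 5-acetyl-6-methoxy-4-pentyl-2,6-bis(trimethylsilyloxy)cyclohexa-1,4-dien-1-yl 4-(benzyloxy)-2-methoxy-6-propylbenzoate (racemic at the ketal carbon) | CCCCCC1=C(C(C)=O)C(OC)(O[Si](C)(C)C)C(OC(=O)c2c(CCC)cc(OCc3ccccc3)cc2OC)=C(O[Si](C)(C)C)C1 | intermediate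
15 | 3-acetyl-2,6-dihydroxy-4-pentylphenyl 4-(benzyloxy)-2-methoxy-6-propylbenzoate | CCCCCc1cc(O)c(OC(=O)c2c(CCC)cc(OCc3ccccc3)cc2OC)c(O)c1C(C)=O | intermediate
16 | 3-acetyl-2,6-dihydroxy-4-pentylphenyl 4-hydroxy-2-methoxy-6-propylbenzoate | CCCCCc1cc(O)c(OC(=O)c2c(CCC)cc(O)cc2OC)c(O)c1C(C)=O | target

Total step count: 9.
Longest linear sequence: 9 steps (1 to 16); 7 and 13 are purchased and enter at steps 5 and 8.

Steps most likely to fail

Step 8. The hindered, fully substituted diene may add too slowly to the internal ynone, so that diene hydrolysis or open-chain conjugate addition without ring closure takes over. The ketal may also collapse by loss of silanol, which would leave a ring A methyl ether. Fallback: ring A is taken from an arene and the depside bond is made by direct acylation, setting out from acid 6 and returning at 15. Commercial olivetol is protected (MOMCl, i-Pr2NEt, CH2Cl2) as 1,3-bis(methoxymethoxy)-5-pentylbenzene F1. Directed ortho-lithiation between the two acetal groups (n-BuLi, THF, 0 °C) gives [2,6-bis(methoxymethoxy)-4-pentylphenyl]lithium F2, which is trapped with B(OMe)3 as dimethyl [2,6-bis(methoxymethoxy)-4-pentylphenyl]boronate F3 and oxidised (H2O2, NaOH) to 2,6-bis(methoxymethoxy)-4-pentylphenol F4. Acid 6 is converted ((COCl)2, cat. DMF, CH2Cl2) into 4-(benzyloxy)-2-methoxy-6-propylbenzoyl chloride F5, which acylates F4 (Et3N, DMAP, CH2Cl2, reflux) to 2,6-bis(methoxymethoxy)-4-pentylphenyl 4-(benzyloxy)-2-methoxy-6-propylbenzoate F6. Acetal cleavage (HCl, MeOH, rt) frees 2,6-dihydroxy-4-pentylphenyl 4-(benzyloxy)-2-methoxy-6-propylbenzoate F7, whose two open ring A positions are equivalent. Titanium-mediated ortho C-acetylation of a phenol (AcCl, TiCl4, CH2Cl2, 0 °C to rt) then gives 15.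

Step 7. The lithium amide may deprotonate the benzylic CH2 of the ortho propyl group instead of the γ-methyl group, and the dienolate may pass the aroyl group to a neighbouring oxygen before it is silylated. Fallback: from keto ester 9 the diene is made without any metal enolate by electrophile-first double enolisation (TMSOTf 2.3 equiv, Et3N, Et2O, 0 °C). The silyl triflate activates first the ketone and then the ester carbonyl, and the amine removes the α- and γ-protons in turn. Compounds 10 and 11 are bypassed, the sequence comes back at diene 12, and no compound outside the list is made.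

Step 5. The carboxylate or bicarbonate may enolise chloride 7 or product 9 instead of substituting, which opens the way to retro-Claisen loss of the acetyl group and to incomplete displacement at the secondary carbon. Fallback: from acid 6 the same C–O bond is made by rhodium carbenoid O–H insertion. Methyl 2-diazo-3-oxobutanoate F8 (from methyl acetoacetate by diazo transfer with p-acetamidobenzenesulfonyl azide and Et3N) is decomposed with catalytic Rh2(OAc)4 in CH2Cl2 at 40 °C in the presence of 6. This base-free reaction returns directly to 9.

Further compounds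
F1 | step 8 | 1,3-bis(methoxymethoxy)-5-pentylbenzene | CCCCCc1cc(OCOC)cc(OCOC)c1
F2 | step 8 | [2,6-bis(methoxymethoxy)-4-pentylphenyl]lithium | CCCCCc1cc(OCOC)c([Li])c(OCOC)c1
F3 | step 8 | dimethyl [2,6-bis(methoxymethoxy)-4-pentylphenyl]boronate | CCCCCc1cc(OCOC)c(B(OC)OC)c(OCOC)c1
F4 | step 8 | 2,6-bis(methoxymethoxy)-4-pentylphenol | CCCCCc1cc(OCOC)c(O)c(OCOC)c1
F5 | step 8 | 4-(benzyloxy)-2-methoxy-6-propylbenzoyl chloride | CCCc1cc(OCc2ccccc2)cc(OC)c1C(=O)Cl
F6 | step 8 | 2,6-bis(methoxymethoxy)-4-pentylphenyl 4-(benzyloxy)-2-methoxy-6-propylbenzoate | CCCCCc1cc(OCOC)c(OC(=O)c2c(CCC)cc(OCc3ccccc3)cc2OC)c(OCOC)c1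
F7 | step 8 | 2,6-dihydroxy-4-pentylphenyl 4-(benzyloxy)-2-methoxy-6-propylbenzoate | CCCCCc1cc(O)c(OC(=O)c2c(CCC)cc(OCc3ccccc3)cc2OC)c(O)c1
F0 | step 7 | none | none
F8 | step 5 | methyl 2-diazo-3-oxobutanoate | CC(=O)C(=[N+]=[N-])C(=O)OC
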